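Readings and results are simulated for substances that don't exist, and the scatter is random.

**Leftover first.** Of the substrate charged, a fraction 53% still stood in the west run at 80.0 min, with 7.5 µM of enzyme. We treat its decay as pseudo-first-order, with enzyme times time as the clock, and we call enzyme times time the dose. That leftover then reads 655 µM·min: the halving dose, the dose that brings a leftover fraction to half of itself at this substrate charge.

the same everywhere: substrate 0.050 M

| run | enzyme | remark | time |
|---|---|---|---|
| north-west | 5 µM | run made earlier |  |
| west | 7.5 µM | run made earlier |  |
| green | 10 µM |  | 80 min |
| violet | 10 µM |  | 40 min |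

| run | time / min | product / % | substrate / % |
|---|---|---|---|
| north-west | 6.00 | 6 | 95 |
| north-west | 12.0 | 13 | 95 |
| north-west | 25.0 | 15 | 86 |
| north-west | 40.0 | 26 | 76 |
| north-west | 80.0 | 35 | 64 |
| west | 6.00 | 7 | 93 |
| west | 12.0 | 13 | 87 |
| west | 25.0 | 21 | 80 |
| west | 40.0 | 28 | 68 |
| west | 80.0 | 50 | 53 |

(scatter of a reading: 2 percentage points)



- which of the two ends with the higher amount of product, in percent of the substrate charged ("neither" if they lie within 2 percentage points) (green / violet / neither)
- product at the end, in percent of the substrate charged, green
- product at the end, in percent of the substrate charged, violet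

**Same dose.** Violet looks like the last north-west reading: twice the enzyme for half the time, a dose of 400 µM·min in both. So we expect violet near the 35% of product that north-west showed. The runs permit this: north-west at 40.0 min and west at 25.0 min, with doses of 200 µM·min and 188 µM·min, kept 76% and 80%, against a scatter of 2 percentage points on each reading.

**Our reckoning.** The halving dose gives violet a product fraction of 34.5%. Green is the same flask read twice as late, and it gets 57.1%. So we expect green to end higher, because its dose exceeds violet's.

**The forecast.** It names green, with 58% for green and 37% for violet, on the ground that “the enzyme appears to act as a simple multiplier of time”. Our violet lies lower than its figure.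

**The result.** Green ends at 55.5% and violet at 37.9%.

    substrate + enzyme → product + enzyme, rate k1*[substrate]^1.5*[enzyme]/(1 + ([substrate]/Kh1)^1.5) (0.0550 M, k = 400 M⁻¹·⁵ s⁻¹)
    enzyme ⇌ dormant form (K = 24.0, k = 4.00 × 10⁻⁴ s⁻¹)
    2 enzyme ⇌ resting dimer, settled at all times (K = 1.20 × 10⁵ M⁻¹)

**Read back.** The halving dose comes to 582 µM·min at violet's reading and 684 µM·min at green's. The violet flask read at 2.5 h gives 921 µM·min, and there our earlier halving dose would have said 79.6% of product against the simulated 67.7%. In violet, enzyme and dormant form relax, by that step alone and both ways together, with a half-life of 27.7 min, shorter than that reading time, and at 150 min the violet catalyst is 11.1% enzyme, 2.98% resting dimer and 85.9% dormant form.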